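**Retrosynthetic overview**

- The oxane ring is closed last: the target acid comes from an acyclic (3S,6R)-hydroxy-tosylate ester by C6–O Williamson closure and saponification.
- That diol ester comes from a bridged methylidene-dioxanone, opened again with C5 equilibrated through the ring lactol (2,5-trans favoured) before hydride reduction.
- The dioxanone (oxane-lactol ring and 1,3-dioxan-4-one ring formed together) comes from a 2-homofarnesylglutaraldehyde and an N-acryloyl sultam by an auxiliary-controlled Baylis–Hillman cascade that sets C2.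
- The dialdehyde comes from 3-homofarnesylpyridine by Birch dearomatisation and hydrolytic excision of nitrogen: the pyridine is a latent 1,5-dialdehyde that supplies C2–C6 of the oxane.
- The 3-alkylpyridine comes from 3-methylpyridine (lateral lithiation) and (2E,6E)-farnesyl bromide.

The enantiomer of the sultam acrylamide that gives the (S)-carbinol is used in the Baylis–Hillman step.

**Step 1**
Reactants: 1 3-methylpyridine; 2 (2E,6E)-farnesyl bromide
Product: 4 3-[(3E,7E)-4,8,12-trimethyltrideca-3,7,11-trien-1-yl]pyridine, via picolyllithium 3 (not isolated)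
Conditions: LiN(iPr)2 (lithium diisopropylamide), THF, −78 °C, 1 h; then 2, −78 → 0 °C
Reagents that add atoms: none
Why: Lateral lithiation of 3-picoline and SN2 alkylation of the picolyl anion by the primary allylic bromide at its α-carbon builds the whole side chain in one step with the alkene geometry untouched; no stereocentre is formed.

**Step 2**
Reactants: 4 3-[(3E,7E)-4,8,12-trimethyltrideca-3,7,11-trien-1-yl]pyridine
Product: 6 rac-2-[(3E,7E)-4,8,12-trimethyltrideca-3,7,11-trien-1-yl]pentanedial, via 1,4-dihydropyridine 5 (not isolated)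
Conditions: Na, EtOH, NH3(l)/THF, −78 → −33 °C; evaporate; then 1 M aq. HCl/Et2O, 0 °C; used crude
Reagents that add atoms: water, O
Why: Birch reduction of the pyridine to the bis-enamine 5 and enamine hydrolysis excise nitrogen as ammonium and unmask the 1,5-dialdehyde, while isolated trisubstituted alkenes are inert to Na/NH3; C5 is created on C-protonation as a racemic but epimerisable α-formyl centre that is corrected in step 4.

**Step 3**
Reactants: 6 rac-2-[(3E,7E)-4,8,12-trimethyltrideca-3,7,11-trien-1-yl]pentanedial; 7 N-acryloylbornane-10,2-sultam (enantiomer chosen for the 5S configuration of 8)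
Product: 8 (1S,5S,8RS)-4-methylidene-8-[(3E,7E)-4,8,12-trimethyltrideca-3,7,11-trien-1-yl]-2,9-dioxabicyclo[3.3.1]nonan-3-one
Conditions: DABCO (0.2 equiv), CH2Cl2, 0 °C, 48 h
Reagents that add atoms: none
Why: Proposed new method: the closest known reaction is the sultam-directed asymmetric Baylis–Hillman reaction, which joins the acrylamide and two aldehyde molecules to a 5-methylidene-1,3-dioxan-4-one with loss of the auxiliary. Here both formyl groups sit in one molecule: the DABCO-derived enolate of 7 adds to the unbranched formyl group (α-branched aldehydes are poor partners) under auxiliary control, which sets the carbinol centre (C5 of 8, C2 of the target). The alkoxide then closes onto the second formyl group as an oxane hemiacetal, which acylates itself on the N-acyl sultam (expelling it) before E1cB loss of DABCO. Both C8 epimers form because 6 is racemic there.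

**Step 4**
Reactants: 8 (1S,5S,8RS)-4-methylidene-8-[(3E,7E)-4,8,12-trimethyltrideca-3,7,11-trien-1-yl]-2,9-dioxabicyclo[3.3.1]nonan-3-one
Product: 10 methyl (3S,6R,9E,13E)-3-hydroxy-6-(hydroxymethyl)-10,14,18-trimethyl-2-methylidenenonadeca-9,13,17-trienoate, via lactol methyl ester 9 (not isolated)
Conditions: K2CO3 (0.3 equiv), MeOH, 0 → 23 °C; then NaBH4, −20 °C
Reagents that add atoms: methanol, CO
Why: Methanolysis of the acyloxy-acetal lactone gives lactol ester 9, whose C5 epimerises through the ring-opened hydroxy aldehyde to the diequatorial 2,5-trans lactol (about 5:1 expected, relayed from C2), and chemoselective NaBH4 reduction of the aldehyde form then freezes C5 as (6R) in 10 without touching the α-substituted acrylate; the minor epimer is removed by chromatography.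

**Step 5**
Reactants: 10 methyl (3S,6R,9E,13E)-3-hydroxy-6-(hydroxymethyl)-10,14,18-trimethyl-2-methylidenenonadeca-9,13,17-trienoate
Product: 13 2-[(2S,5R)-5-[(3E,7E)-4,8,12-trimethyltrideca-3,7,11-trien-1-yl]oxan-2-yl]prop-2-enoic acid, via primary tosylate 11 (not isolated), via oxane methyl ester 12 (not isolated)
Conditions: TsCl, Et3N, Me3N·HCl (cat.), CH2Cl2, 0 °C; then LiOH, THF/H2O, 23 → 45 °C; aq. HCl to pH 3
Reagents that add atoms: p-toluenesulfonyl chloride, Cc1ccc(cc1)S(Cl)(=O)=O (tosyl group, present in 11 only); lithium hydroxide, [Li+].[OH-] (carboxyl OH oxygen of 13)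
Why: Selective sulfonylation of the primary alcohol, intramolecular Williamson etherification (6-exo-tet, C2–O bond never broken, no oxocarbenium next to the olefin-bearing C5 that could undergo Prins capture) and ester saponification give the acid with both stereocentres untouched.

**Compound list**

1 | 3-methylpyridine (3-picoline) | Cc1cccnc1 | starting material
2 | (2E,6E)-farnesyl bromide | BrC/C=C(\C)CC/C=C(\C)CCC=C(C)C | starting material
3 | (pyridin-3-ylmethyl)lithium | [Li]Cc1cccnc1 | intermediate
4 | 3-[(3E,7E)-4,8,12-trimethyltrideca-3,7,11-trien-1-yl]pyridine | c1cc(CC/C=C(\C)CC/C=C(\C)CCC=C(C)C)cnc1 | intermediate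
5 | 3-[(3E,7E)-4,8,12-trimethyltrideca-3,7,11-trien-1-yl]-1,4-dihydropyridine | N1C=C(CC/C=C(\C)CC/C=C(\C)CCC=C(C)C)CC=C1 | intermediate
6 | rac-2-[(3E,7E)-4,8,12-trimethyltrideca-3,7,11-trien-1-yl]pentanedial | O=CCCC(C=O)CC/C=C(\C)CC/C=C(\C)CCC=C(C)C | intermediate
7 | N-acryloylbornane-10,2-sultam (acrylamide of one enantiomer of 2,10-camphorsultam; the SMILES omits its configuration) | O=S1(=O)CC23CCC(CC2N1C(=O)C=C)C3(C)C | starting material
8 | (1S,5S,8RS)-4-methylidene-8-[(3E,7E)-4,8,12-trimethyltrideca-3,7,11-trien-1-yl]-2,9-dioxabicyclo[3.3.1]nonan-3-one (both C8 epimers) | C=C1C(=O)O[C@@H]2O[C@H]1CCC2CC/C=C(\C)CC/C=C(\C)CCC=C(C)C | intermediate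
9 | methyl 2-[(2S,5R)-6-hydroxy-5-[(3E,7E)-4,8,12-trimethyltrideca-3,7,11-trien-1-yl]oxan-2-yl]prop-2-enoate (both C6 anomers) | C=C(C(=O)OC)[C@@H]1CC[C@@H](CC/C=C(\C)CC/C=C(\C)CCC=C(C)C)C(O)O1 | intermediate
10 | methyl (3S,6R,9E,13E)-3-hydroxy-6-(hydroxymethyl)-10,14,18-trimethyl-2-methylidenenonadeca-9,13,17-trienoate | C=C(C(=O)OC)[C@@H](O)CC[C@H](CO)CC/C=C(\C)CC/C=C(\C)CCC=C(C)C | intermediate
11 | methyl (3S,6R,9E,13E)-3-hydroxy-10,14,18-trimethyl-2-methylidene-6-[(tosyloxy)methyl]nonadeca-9,13,17-trienoate | C=C(C(=O)OC)[C@@H](O)CC[C@H](COS(=O)(=O)c1ccc(C)cc1)CC/C=C(\C)CC/C=C(\C)CCC=C(C)C | intermediate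
12 | methyl 2-[(2S,5R)-5-[(3E,7E)-4,8,12-trimethyltrideca-3,7,11-trien-1-yl]oxan-2-yl]prop-2-enoate | C=C(C(=O)OC)[C@@H]1CC[C@@H](CC/C=C(\C)CC/C=C(\C)CCC=C(C)C)CO1 | intermediate
13 | 2-[(2S,5R)-5-[(3E,7E)-4,8,12-trimethyltrideca-3,7,11-trien-1-yl]oxan-2-yl]prop-2-enoic acid | C=C(C(=O)O)[C@@H]1CC[C@@H](CC/C=C(\C)CC/C=C(\C)CCC=C(C)C)CO1 | target

**Step count and risks**

Total step count: 5. Longest linear sequence: 5 (1 → 4 → 6 → 8 → 10 → 13; compound 7 is bought).

The three steps most likely to fail:

Step 3 (new intramolecular cascade; oligomers or reaction at the wrong formyl group). Fallback, from 6: replace auxiliary control by catalyst control. α-Isocupreine (10 mol %, the (S)-selective quinine-derived counterpart of β-isocupreidine) and 1,1,1,3,3,3-hexafluoropropan-2-yl acrylate in DMF at −55 °C would give the lactol ester 1,1,1,3,3,3-hexafluoropropan-2-yl 2-[(2S)-6-hydroxy-5-[(3E,7E)-4,8,12-trimethyltrideca-3,7,11-trien-1-yl]oxan-2-yl]prop-2-enoate F2 (C5 epimers, some 8 alongside). The K2CO3/MeOH stage of step 4 transesterifies F2 and the route is rejoined at 9.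

Step 2 (over-reduction or coupling in the Birch step; the free dialdehyde oligomerises readily). Fallback, from 4: catalytic hydride transfer instead of dissolving metal. [Ru(p-cymene)Cl2]2 (1 mol %) and pinacolborane at 50 °C would give the N-boryl dihydropyridine 1-(4,4,5,5-tetramethyl-1,3,2-dioxaborolan-2-yl)-3-[(3E,7E)-4,8,12-trimethyltrideca-3,7,11-trien-1-yl]-1,4-dihydropyridine F1, which is stable enough to purify. Hydrolysis with 1 M HCl/Et2O at 0 °C immediately before use returns to 6.

Step 4 (methoxide or the aldehyde enolate may add to the acrylate ester during C5 equilibration). Fallback, from 8: open the lactone with LiOH in THF/H2O, so that the acrylate is a carboxylate and no longer a Michael acceptor while C5 equilibrates, then add NaBH4 in the same flask to give (3S,6R,9E,13E)-3-hydroxy-6-(hydroxymethyl)-10,14,18-trimethyl-2-methylidenenonadeca-9,13,17-trienoic acid F3. Esterification with Me3SiCHN2 in MeOH/toluene returns to 10.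

**Further compounds**

F1 | step 2 | 1-(4,4,5,5-tetramethyl-1,3,2-dioxaborolan-2-yl)-3-[(3E,7E)-4,8,12-trimethyltrideca-3,7,11-trien-1-yl]-1,4-dihydropyridine | CC1(C)OB(OC1(C)C)N1C=CCC(CC/C=C(\C)CC/C=C(\C)CCC=C(C)C)=C1
F2 | step 3 | 1,1,1,3,3,3-hexafluoropropan-2-yl 2-[(2S)-6-hydroxy-5-[(3E,7E)-4,8,12-trimethyltrideca-3,7,11-trien-1-yl]oxan-2-yl]prop-2-enoate | C=C(C(=O)OC(C(F)(F)F)C(F)(F)F)[C@@H]1CCC(CC/C=C(\C)CC/C=C(\C)CCC=C(C)C)C(O)O1
F3 | step 4 | (3S,6R,9E,13E)-3-hydroxy-6-(hydroxymethyl)-10,14,18-trimethyl-2-methylidenenonadeca-9,13,17-trienoic acid | C=C(C(=O)O)[C@@H](O)CC[C@H](CO)CC/C=C(\C)CC/C=C(\C)CCC=C(C)C
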